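In a one-step world substrate meets partner and gives target, and autumn is a subtraction: partner is the limiting reagent, 13.3 mM against 19 mM, so target stops at 70.0% of the substrate charged.

| flask | substrate | partner | protic impurity | temperature | remark | time |
|---|---|---|---|---|---|---|
| zeta | 19 mM | 13.3 mM | 0.38 mM | 10 °C | run made earlier |  |
| beta | 19 mM | 6.7 mM | 0.38 mM | 25 °C | run made earlier |  |
| gamma | 19 mM | 10 mM | 0.38 mM | 10 °C | run made earlier |  |
| theta | 9.5 mM | 13.3 mM | 0.38 mM | 25 °C | run made earlier |  |
| autumn | 19 mM | 13.3 mM | 0.380 mM | 25 °C | everything together at the start | 4.0 min |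
| dawn | 19 mM (fed, over 3.0 min) | 13.3 mM | 0.380 mM | 25 °C | all else is in the flask from the start; the feed brings no volume worth counting | 4.0 min |
| winter | 19 mM | 13.3 mM (fed, over 3.0 min) | 0.380 mM | 25 °C | all else is in the flask from the start; the feed brings no volume worth counting | 4.0 min |
| summer | 19 mM (fed, over 3.0 min) | 13.3 mM | 0.380 mM |  | the addition at −5 °C, then warmed to 25 °C; the feed brings no volume worth counting | 4.0 min |

- zeta (time / min: target / %, substrate / %): 0.667: 14.3, 59.4; 2.00: 28.2, 32.1; 3.00: 30.7, 22.2; 5.00: 36.9, 13.0
- beta (time / min: target / %, substrate / %): 0.333: 11.3, 65.1; 0.833: 12.5, 40.6; 1.50: 15.9, 27.7; 2.50: 21.0, 17.3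
- gamma (time / min: target / %, substrate / %): 0.667: 10.7, 63.6; 2.00: 21.7, 37.0; 3.00: 24.1, 24.8; 5.00: 29.0, 16.1
- theta (time / min: target / %, substrate / %): 0.333: 18.6, 68.8; 0.833: 35.2, 40.6; 1.50: 44.1, 26.3; 2.50: 53.0, 17.0

(scatter of a reading: 1 percentage point)

* the flask that comes out highest in amount of target, in percent of the substrate charged, or "all alike" when all lie within 1.5 percentage points (autumn / dawn / winter / summer / all alike)
* target at the end, in percent of the substrate charged, autumn
* target at the end, in percent of the substrate charged, dawn
* target at the end, in percent of the substrate charged, winter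
* target at the end, in percent of the substrate charged, summer

- a species is counted by the substrate in it: one homo dimer counts as two
- candidate steps: substrate + partner -> target; 2 partner -> side product; partner + protic impurity -> quenched reagent; 2 substrate -> homo dimer

Now we add the road to homo dimer. In theta at 2.50 min, substrate stands at 17.0% and target at 53.0%, so we read the missing 30.0% as homo dimer. The target road goes as [substrate][partner] and the dimer road as [substrate]², so target over dimer is σ[partner]/[substrate]. We replace each curve by the mean of its start and end, taking from the partner what the protic impurity and the target use. Theta then reads 0.944. Beta, at 2.50 min, with partner over substrate 0.353 instead of 1.40, reads 0.877. We carry their mean, σ = 0.910, the selectivity factor: target road over dimer road at equal [partner] and [substrate].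

In autumn the ratio opens at 0.637, so the dimer road leads at first. Then the rest: the protic impurity takes hardly any of the partner, leaving 12.9 mM, and we leave out the side product. Suppose the substrate is used up by 4.0 min, so its mean is 9.50 mM. Target made lowers mean partner, and in our ratio the share going to target rises with mean partner. The value satisfying both is 8.60 mM, or 45.2%. In dawn part of the charge arrives late. At equal [partner], lower [substrate] lifts the share, but a share doesn't tell how much has reacted by 4.0 min, so we commit to a number for autumn.

The forecast named dawn, with 43%, 44%, 23% and 33% for autumn, dawn, winter and summer, and wrote of dawn that “substrate is left over at the end”. The simulation gives 42.6%, 40.7%, 23.0% and 32.4%, so autumn comes highest, and our reckoning for autumn stands 2.6 percentage points above the simulated value.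

    substrate + partner → target (k = 0.980 L mol⁻¹ s⁻¹, Ea = 40.0 kJ mol⁻¹)
    2 partner → side product (k = 0.0580 L mol⁻¹ s⁻¹, Ea = 41.0 kJ mol⁻¹)
    partner + protic impurity → quenched reagent (k = 570 L mol⁻¹ s⁻¹, Ea = 43.0 kJ mol⁻¹)
    2 substrate → homo dimer (k = 0.570 L mol⁻¹ s⁻¹, Ea = 35.0 kJ mol⁻¹)
    (constants at 25 °C)

In autumn, substrate used by the target step over that used by the dimer step is 0.60 at the start, where σ gave 0.637, and 2.3 at 4.00 min. In autumn the dimer step reaches the midpoint of its turnover up to 4.0 min at 0.326 min, earlier than the target step at 0.507 min. For a neighbour of autumn with 8.0 mM of partner, σ and the same means give 31.0%. The computed flask gives 27.9%, with 10.6% of the substrate still there.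

The readings are calculated from invented constants, and the scatter is random.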